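Assumption: the target is achiral (no stereocentre, no stereoaxis), so there is no enantiomer to select. The SMILES shows the neutral bis(hydrogen sulfate), so the sulfate esters are carried as triethylammonium salts and the acid form is released in the last operation.

**Retrosynthetic overview**
1. The target comes from a benzylic alcohol that already carries the aryl sulfate (para to CH2OH) and a TIPS ether on the other phenol, by benzylic O-sulfation, Si–O cleavage and cation exchange.
2. The key disconnection is aryl–CH2OH: an electrophilic aryl C–Br carbon joins a hydroxymethyl carbanion equivalent (Bu3SnCH2OH). It is run late, as a site-selective mono-coupling on a 1,2,3-tribromoarene that keeps its other two bromines.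
3. The tribromoaryl sulfate comes from 3,4,5-tribromocatechol in one flask: bulky silyl on the OH next to C–H, sulfate on the OH next to C–Br.
4. 3,4,5-Tribromocatechol comes from catechol and 3 Br2.
5. No ring is formed; the only ring (benzene) is bought with catechol.

**Route**

Step 1
Reactants: 1 catechol (benzene-1,2-diol)
Product: 2 3,4,5-tribromobenzene-1,2-diol (3,4,5-tribromocatechol)
Conditions: Br2 (3.0 equiv), AcOH, 0 °C to rt; recrystallise
Reagents that add atoms: bromine (Br2), BrBr
Why: Electrophilic aromatic bromination in which the first two bromines enter para to the two hydroxyls, the third takes one of the two equivalent remaining ortho sites so that only one tribromide can form, and the falling ring reactivity together with exact stoichiometry holds back the fourth bromination (traces of di- and tetrabromide go on recrystallisation); no stereocentre is created.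

Step 2
Reactants: 2 3,4,5-tribromocatechol
Product: 4 triethylammonium 2,3,4-tribromo-6-(triisopropylsilyloxy)phenyl sulfate, via mono-TIPS ether 3 (not isolated)
Conditions: TIPSCl (1.0 equiv), Et3N (2.5 equiv), DMF, 0 °C to rt, Ar; then SO3·NEt3 (2.5 equiv), 45 °C; CH2Cl2/H2O, SiO2 (CH2Cl2/MeOH, 1% Et3N)
Reagents that add atoms: triisopropylsilyl chloride (TIPSCl), CC(C)[Si](Cl)(C(C)C)C(C)C; sulfur trioxide-triethylamine complex (SO3·NEt3), CC[N+](CC)(CC)S(=O)(=O)[O-]
Why: Sterically governed O-silylation followed by sulfuryl transfer from an amine-SO3 complex: the bulky silyl chloride takes the hydroxyl that has a C–H neighbour, this isomer is also the thermodynamic one because it leaves the more acidic bromine-flanked phenol free, and that phenoxide is capped at once as the sulfate monoester, which fixes the regiochemistry and puts the aryl sulfate in place before any benzylic leaving group exists; no stereocentre is created.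

Step 3
Reactants: 4 triethylammonium 2,3,4-tribromo-6-(triisopropylsilyloxy)phenyl sulfate; 5 (tributylstannyl)methanol (Bu3SnCH2OH)
Product: 6 triethylammonium 2,3-dibromo-4-(hydroxymethyl)-6-(triisopropylsilyloxy)phenyl sulfate
Conditions: 5 (1.1 equiv), Pd(PPh3)4 (5 mol %), 1,4-dioxane, 95 °C, 14 h, Ar; MeCN/hexane partition, SiO2
Reagents that add atoms: none
Why: Migita-Kosugi-Stille hydroxymethylation in which the alpha-hydroxystannane acts as a hydroxymethyl carbanion (formaldehyde carbon with inverted polarity) toward an aryl carbon that is itself an electrophile, and zerovalent palladium should insert only into the C–Br bond that has an ortho hydrogen and lies para to the weakly donating sulfate, since the middle bromine is walled in by two bromines and sits para to the siloxy donor and the third is walled in by bromine and sulfate, in line with the terminal selectivity of 1,2,3-trihaloarenes and the para selectivity of 2,4-dibromophenol derivatives, while the product keeps only doubly ortho-substituted C–Br bonds and so resists a second coupling; no stereocentre is created.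

Step 4
Reactants: 6 triethylammonium 2,3-dibromo-4-(hydroxymethyl)-6-(triisopropylsilyloxy)phenyl sulfate
Product: 9 2,3-dibromo-5-hydroxy-4-(sulfooxy)benzyl hydrogen sulfate, via silylated bis-sulfate salt 7 (not isolated), via desilylated bis-sulfate salt 8 (not isolated)
Conditions: SO3·NEt3 (2 equiv), DMF, rt; MeOH, 1 h (destroys excess reagent); NH4F (5 equiv), rt; C18 silica (H2O/MeOH); sulfonic acid cation-exchange resin (H+ form), H2O, 0 °C; freeze-dry
Reagents that add atoms: sulfur trioxide-triethylamine complex (SO3·NEt3), CC[N+](CC)(CC)S(=O)(=O)[O-]
Why: O-Sulfation of the only free hydroxyl, fluoride-induced cleavage of the aryl silyl ether and cation exchange: because the para oxygen is already sulfated the benzylic sulfate cannot collapse to a para-quinone methide, the phenol unmasked by fluoride is meta to the benzylic carbon, sulfate monoester anions ignore neutral fluoride in methanol, and short cold contact with the resin followed by freeze-drying limits acid hydrolysis of the aryl sulfate; no stereocentre is created.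

**Compound list**
1 | catechol (benzene-1,2-diol) | Oc1ccccc1O | starting material
2 | 3,4,5-tribromobenzene-1,2-diol | Oc1cc(Br)c(Br)c(Br)c1O | intermediate
3 | 2,3,4-tribromo-6-(triisopropylsilyloxy)phenol (free OH next to C–Br, silyl ether next to C–H) | Oc1c(Br)c(Br)c(Br)cc1O[Si](C(C)C)(C(C)C)C(C)C | intermediate
4 | triethylammonium 2,3,4-tribromo-6-(triisopropylsilyloxy)phenyl sulfate | CC[NH+](CC)CC.[O-]S(=O)(=O)Oc1c(Br)c(Br)c(Br)cc1O[Si](C(C)C)(C(C)C)C(C)C | intermediate
5 | (tributylstannyl)methanol | CCCC[Sn](CO)(CCCC)CCCC | starting material
6 | triethylammonium 2,3-dibromo-4-(hydroxymethyl)-6-(triisopropylsilyloxy)phenyl sulfate | CC[NH+](CC)CC.[O-]S(=O)(=O)Oc1c(Br)c(Br)c(CO)cc1O[Si](C(C)C)(C(C)C)C(C)C | intermediate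
7 | bis(triethylammonium) 2,3-dibromo-4-(sulfonatooxy)-5-(triisopropylsilyloxy)benzyl sulfate | CC[NH+](CC)CC.CC[NH+](CC)CC.[O-]S(=O)(=O)OCc1cc(O[Si](C(C)C)(C(C)C)C(C)C)c(OS(=O)(=O)[O-])c(Br)c1Br | intermediate
8 | bis(triethylammonium) 2,3-dibromo-5-hydroxy-4-(sulfonatooxy)benzyl sulfate | CC[NH+](CC)CC.CC[NH+](CC)CC.[O-]S(=O)(=O)OCc1cc(O)c(OS(=O)(=O)[O-])c(Br)c1Br | intermediate
9 | 2,3-dibromo-5-hydroxy-4-(sulfooxy)benzyl hydrogen sulfate (achiral) | O=S(=O)(O)OCc1cc(O)c(OS(=O)(=O)O)c(Br)c1Br | target

**Total step count:** 4. **Longest linear sequence:** 4 (1 → 2 → 4 → 6 → 9).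

**Steps most likely to fail**

First, step 3. The risks are insertion into the wrong C–Br bond, double coupling, and slow transfer of CH2OH from tin.
- The fallback keeps a polarity-inverted one-carbon unit but moves to the aldehyde oxidation level and away from tin.
- It sets out from 4. Nitromethane, a formyl anion equivalent, is coupled under Pd2(dba)3, XPhos (2-dicyclohexylphosphino-2',4',6'-triisopropylbiphenyl), K3PO4, MeNO2, 4 Å sieves, 55 °C.
- The bulky ligand sharpens the steric choice of the bromine next to C–H. The product rests in the flask as its nitronate, whose charge shuts down a second oxidative addition.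
- Ion-pair extraction from triethylammonium acetate buffer gives triethylammonium 2,3-dibromo-4-(nitromethyl)-6-(triisopropylsilyloxy)phenyl sulfate F1.
- A reductive Nef reaction (aqueous TiCl3 buffered with NH4OAc, THF, 0 °C to rt) gives triethylammonium 2,3-dibromo-4-formyl-6-(triisopropylsilyloxy)phenyl sulfate F2.
- NaBH4 in EtOH at 0 °C reduces the aldehyde to 6, where the route is rejoined.

Second, step 2. The risks are imperfect choice between the two hydroxyls, silyl scrambling before the sulfate is on, and a hindered phenoxide that is slow to sulfate in an unpurified mixture.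
- The fallback replaces selective protection by exhaustive protection and convergent mono-deprotection, with isolation of the phenol.
- It sets out from 2. TIPSOTf and 2,6-lutidine in CH2Cl2 give 1,2,3-tribromo-4,5-bis(triisopropylsilyloxy)benzene F3.
- One equivalent of Bu4NF in THF (−78 °C to 0 °C) removes one silyl group.
- Whichever Si–O bond breaks first, the 1,4 oxygen-to-oxygen silyl shift of the resulting phenoxide funnels the material to the less crowded isomer with the better stabilised phenoxide.
- That isomer is 3, where the route is rejoined. It is now purified before a separate sulfation to 4.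

Third, step 4. The risks are substitution at the benzylic sulfate during the fluoride/methanol stage, sluggish desilylation next to an anionic sulfate, and loss of the acid form on isolation.
- The fallback inverts the order and relies on chemoselectivity instead of protection.
- It sets out from 6. NH4F in MeOH first gives triethylammonium 2,3-dibromo-6-hydroxy-4-(hydroxymethyl)phenyl sulfate F4.
- SO3·NEt3 (1.2 equiv) in DMF at rt, without added base, then sulfates only the primary alcohol. The neutral phenol is a poor nucleophile and is hydrogen-bonded to and shielded by the neighbouring anionic sulfate.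
- This gives 8, where the route is rejoined for the cold cation exchange.

**Further compounds**
F1 | step 3 | triethylammonium 2,3-dibromo-4-(nitromethyl)-6-(triisopropylsilyloxy)phenyl sulfate | CC[NH+](CC)CC.[O-]S(=O)(=O)Oc1c(Br)c(Br)c(C[N+](=O)[O-])cc1O[Si](C(C)C)(C(C)C)C(C)C
F2 | step 3 | triethylammonium 2,3-dibromo-4-formyl-6-(triisopropylsilyloxy)phenyl sulfate | CC[NH+](CC)CC.[O-]S(=O)(=O)Oc1c(Br)c(Br)c(C=O)cc1O[Si](C(C)C)(C(C)C)C(C)C
F3 | step 2 | 1,2,3-tribromo-4,5-bis(triisopropylsilyloxy)benzene | CC(C)[Si](Oc1cc(Br)c(Br)c(Br)c1O[Si](C(C)C)(C(C)C)C(C)C)(C(C)C)C(C)C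
F4 | step 4 | triethylammonium 2,3-dibromo-6-hydroxy-4-(hydroxymethyl)phenyl sulfate | CC[NH+](CC)CC.[O-]S(=O)(=O)Oc1c(Br)c(Br)c(CO)cc1O
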